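**Retrosynthetic overview**
- Pendant lactone last: vinylogous Mannich addition of a 3-methyl-2-silyloxyfuran to the C3 iminium ion of a tricyclic lactam, then butenolide hydrogenation; the C13 hydroxyl comes from convex-face enolate hydroxylation just before.
- Pyrrolidinone and trans-fused azepane together: one tertiary nitro group is reduced, the amine lactamises onto a γ-ester and is N-alkylated by a chlorobutyl arm in the same flask (key step, two rings).
- Cyclopentane: intramolecular nitro-Michael addition of a secondary nitronate to a 3-methylbutenolide (C9a–C12 bond, quaternary C9a).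
- Ring-fused lactone: Sakurai 2-(ethoxycarbonyl)allylation of an aldehyde, then exo-to-endo isomerisation; C9/C10 come from an organocatalytic butanal–nitroalkene Michael addition.
- Ring order: ring-fused lactone, then cyclopentane, then pyrrolidinone plus azepane (one operation), then pendant lactone.

Assumption: 5-chloropentanal is bought as such; positions are named by Stemona-type numbering (N4, C3, C5–C9, quaternary C9a, C10 bearing ethyl, C11–C14 ring-fused lactone, C18–C21 pendant lactone), and the C13 epimer mixture present before step 7 is carried on.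

**Step 1**
Reactants: 1 5-chloropentanal; 2 methyl 4-nitrobutanoate
Product: 5 methyl (E)-9-chloro-4-nitronon-4-enoate, via nitro alcohol 3 (not isolated), via nitro mesylate 4 (not isolated)
Conditions: 1,1,3,3-tetramethylguanidine (10 mol %), THF, 0 °C to rt; then MsCl, Et3N, CH2Cl2, −10 °C to rt
Reagents that add atoms: none
Why: Henry (nitroaldol) addition followed by mesylation and E1cB elimination gives the conjugated nitroalkene, the (E) isomer (alkyl chain trans to NO2) being the thermodynamic one, and no stereocentre is carried forward.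

**Step 2**
Reactants: 5 methyl (E)-9-chloro-4-nitronon-4-enoate; 6 butanal
Product: 7 methyl (5R,6R)-5-(4-chlorobutyl)-6-formyl-4-nitrooctanoate (C4 epimers)
Conditions: (S)-α,α-diphenylprolinol trimethylsilyl ether (20 mol %), 4-nitrophenol (20 mol %), toluene, 0 °C to rt
Reagents that add atoms: none
Why: Enamine-catalysed Michael addition of an aldehyde to a nitroalkene (Hayashi type), in which the (S)-catalyst enamine of butanal attacks the β-carbon through the acyclic synclinal transition state and sets C10 and C9 as the syn (R,R) pair that becomes trans on the later cyclopentane, α-substituted nitroalkenes being slower but known acceptors, while the nitro carbon is left as a mixture because step 5 re-forms it.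

**Step 3**
Reactants: 7 methyl (5R,6R)-5-(4-chlorobutyl)-6-formyl-4-nitrooctanoate; 8 ethyl 2-[(trimethylsilyl)methyl]prop-2-enoate
Product: 10 methyl (5R,6R)-5-(4-chlorobutyl)-6-[(2R)-4-methylidene-5-oxooxolan-2-yl]-4-nitrooctanoate, via hydroxy ester 9 (not isolated)
Conditions: TiCl4, CH2Cl2, −78 °C; then TsOH·H2O (cat.), CH2Cl2, rt
Reagents that add atoms: none
Why: Hosomi–Sakurai 2-(alkoxycarbonyl)allylation through an open transition state under Felkin–Anh control (branched C9 anti to the incoming allylsilane, ethyl as medium group) sets C11 with its oxygen syn to the ethyl group along the chain (trans on the later ring), acid then closes the γ-lactone, and the minor C11 epimer is removed by chromatography.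

**Step 4**
Reactants: 10 methyl (5R,6R)-5-(4-chlorobutyl)-6-[(2R)-4-methylidene-5-oxooxolan-2-yl]-4-nitrooctanoate
Product: 11 methyl (5R,6R)-5-(4-chlorobutyl)-6-[(2S)-4-methyl-5-oxo-2,5-dihydrofuran-2-yl]-4-nitrooctanoate
Conditions: RhCl3·3H2O (5 mol %), MeOH, 60 °C
Reagents that add atoms: none
Why: Rhodium hydride addition–elimination (alkene isomerisation) moves the exocyclic double bond into the ring to give the thermodynamically preferred conjugated butenolide under neutral conditions that leave C9, C10 and C11 untouched (the descriptor at C11 changes only by priority).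

**Step 5**
Reactants: 11 methyl (5R,6R)-5-(4-chlorobutyl)-6-[(2S)-4-methyl-5-oxo-2,5-dihydrofuran-2-yl]-4-nitrooctanoate
Product: 12 methyl 3-[(3aR,4S,5R,6R,6aS)-5-(4-chlorobutyl)-6-ethyl-3-methyl-4-nitro-2-oxohexahydro-2H-cyclopenta[b]furan-4-yl]propanoate (epimers at the lactone α-carbon)
Conditions: DBU (0.5 equiv), MeCN (0.02 M), −20 to 0 °C; AcOH quench
Reagents that add atoms: none
Why: Intramolecular nitro-Michael addition (5-exo-trig) of the nitronate to the butenolide β-carbon necessarily gives the cis ring fusion at C12, and C9a is set under kinetic control because the nitronate reacts in the rotamer free of A(1,3) strain (H9 eclipsing the C=N–O unit, C8 chain on the face away from the acceptor) through an open, non-chelated transition state, which places the nitro group trans to the C8 chain and to the lactone and the ester arm cis to both.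

**Step 6**
Reactants: 12 methyl 3-[(3aR,4S,5R,6R,6aS)-5-(4-chlorobutyl)-6-ethyl-3-methyl-4-nitro-2-oxohexahydro-2H-cyclopenta[b]furan-4-yl]propanoate
Product: 15 (9R,9aS,10R,11S,12R)-tricyclic lactam lactone (target core; lactam carbonyl at C3; hydrogen at C13), via amino ester 13 (not isolated), via chloro lactam 14 (not isolated)
Conditions: H2 (4 bar), Raney Ni, MeOH, 40 °C; filter, evaporate; then NaH, Bu4NI (10 mol %), THF–DMF, 0 °C to rt, no intermediate purification
Reagents that add atoms: none
Why: Hydrogenation of the tertiary nitro group gives the tert-alkyl amine, which lactamises onto the γ-ester (5-exo-trig) and, after deprotonation, closes the azepane by iodide-assisted 7-exo-tet N-alkylation, so pyrrolidinone and azepane form in one operation with no stereocentre touched, the trans ring fusion following from nitrogen and the C8 chain being trans on the cyclopentane.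

**Step 7**
Reactants: 15 (9R,9aS,10R,11S,12R)-tricyclic lactam lactone
Product: 16 (13S)-13-hydroxy tricyclic lactam lactone
Conditions: KN(SiMe3)2 (1.2 equiv), THF, −78 °C; then trans-2-(phenylsulfonyl)-3-phenyloxaziridine, −78 °C; aq NH4Cl
Reagents that add atoms: trans-2-(phenylsulfonyl)-3-phenyloxaziridine, O=S(=O)(N1OC1c1ccccc1)c1ccccc1
Why: Davis oxaziridine hydroxylation of the lactone potassium enolate (the lactone α-CH is more acidic than the lactam α-CH2), the oxidant approaching the convex face anti to the quaternary C9a so that OH ends cis to H12 and the methyl group points into the concave face, which is the (13S) configuration.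

**Step 8**
Reactants: 17 3-methylfuran-2(5H)-one
Product: 18 triisopropyl[(3-methylfuran-2-yl)oxy]silane
Conditions: TIPSOTf, Et3N, CH2Cl2, 0 °C
Reagents that add atoms: triisopropylsilyl trifluoromethanesulfonate, CC(C)[Si](OS(=O)(=O)C(F)(F)F)(C(C)C)C(C)C
Why: Soft enolisation and O-silylation of the butenolide dienolate gives the aromatic 2-silyloxyfuran, with no stereocentre involved.

**Step 9**
Reactants: 16 (13S)-13-hydroxy tricyclic lactam lactone; 18 triisopropyl[(3-methylfuran-2-yl)oxy]silane
Product: 20 (3S,18S)-butenolide adduct (target with a C19=C20 double bond), via silyl acetal 19 (not isolated)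
Conditions: IrCl(CO)(PPh3)2 (1 mol %), (Me2HSi)2O (3 equiv), toluene, rt; then 18, 2-nitrobenzoic acid, MeCN, 0 °C to rt; aq NaHCO3
Reagents that add atoms: none
Why: IrCl(CO)(PPh3)2-catalysed hydrosilylation (monovalent iridium) reduces only the tertiary lactam to the N,O-silyl acetal, which the acid ionises to the C3 iminium ion, and vinylogous Mukaiyama–Mannich addition of 18 through its C5 then occurs on the face away from the azepane methylenes (C3 substituent cis to C12 and trans to C9, 3S) with the threo-type preference usual for 2-silyloxyfurans and cyclic iminium ions (18S), any silylated tertiary alcohol being freed on work-up.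

**Step 10**
Reactants: 20 (3S,18S)-butenolide adduct
Product: 21 CNP0260919.2 (3S,9R,9aS,10R,11S,12R,13S,18S,20S)
Conditions: H2 (1 atm), 10% Pd/C, EtOH–AcOH (10:1), rt
Reagents that add atoms: none
Why: Heterogeneous hydrogenation adds H2 cis to the butenolide from the face opposite the C18 substituent, giving the cis-disubstituted lactone (20S) and leaving all other centres unchanged.

**Compound list**
1 | 5-chloropentanal | O=CCCCCCl | starting material
2 | methyl 4-nitrobutanoate | COC(=O)CCC[N+](=O)[O-] | starting material
3 | methyl 9-chloro-5-hydroxy-4-nitrononanoate (diastereomers) | COC(=O)CCC([N+](=O)[O-])C(O)CCCCCl | intermediate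
4 | methyl 9-chloro-5-(methanesulfonyloxy)-4-nitrononanoate (diastereomers) | COC(=O)CCC([N+](=O)[O-])C(OS(C)(=O)=O)CCCCCl | intermediate
5 | methyl (E)-9-chloro-4-nitronon-4-enoate | COC(=O)CC/C(=C\CCCCCl)[N+](=O)[O-] | intermediate
6 | butanal | CCCC=O | starting material
7 | methyl (5R,6R)-5-(4-chlorobutyl)-6-formyl-4-nitrooctanoate (C4 epimers) | CC[C@@H](C=O)[C@@H](CCCCCl)C(CCC(=O)OC)[N+](=O)[O-] | intermediate
8 | ethyl 2-[(trimethylsilyl)methyl]prop-2-enoate | C=C(C[Si](C)(C)C)C(=O)OCC | starting material
9 | methyl (5R,6R)-5-(4-chlorobutyl)-6-[(1R)-3-(ethoxycarbonyl)-1-hydroxybut-3-en-1-yl]-4-nitrooctanoate | CC[C@@H]([C@H](O)CC(=C)C(=O)OCC)[C@@H](CCCCCl)C(CCC(=O)OC)[N+](=O)[O-] | intermediate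
10 | methyl (5R,6R)-5-(4-chlorobutyl)-6-[(2R)-4-methylidene-5-oxooxolan-2-yl]-4-nitrooctanoate | CC[C@@H]([C@H]1CC(=C)C(=O)O1)[C@@H](CCCCCl)C(CCC(=O)OC)[N+](=O)[O-] | intermediate
11 | methyl (5R,6R)-5-(4-chlorobutyl)-6-[(2S)-4-methyl-5-oxo-2,5-dihydrofuran-2-yl]-4-nitrooctanoate | CC[C@@H]([C@H]1C=C(C)C(=O)O1)[C@@H](CCCCCl)C(CCC(=O)OC)[N+](=O)[O-] | intermediate
12 | methyl 3-[(3aR,4S,5R,6R,6aS)-5-(4-chlorobutyl)-6-ethyl-3-methyl-4-nitro-2-oxohexahydro-2H-cyclopenta[b]furan-4-yl]propanoate (nitro trans to the chlorobutyl chain and to the lactone; C3 epimers) | CC[C@H]1[C@@H]2OC(=O)C(C)[C@@H]2[C@]([N+](=O)[O-])(CCC(=O)OC)[C@@H]1CCCCCl | intermediate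
13 | amino ester: the 4-amino analogue of 12, same configuration | CC[C@H]1[C@@H]2OC(=O)C(C)[C@@H]2[C@](N)(CCC(=O)OC)[C@@H]1CCCCCl | intermediate
14 | chloro spiro-lactam: pyrrolidin-2-one spiro-fused at C9a, N trans to the 4-chlorobutyl chain | CC[C@H]1[C@@H]2OC(=O)C(C)[C@@H]2[C@]2(CCC(=O)N2)[C@@H]1CCCCCl | intermediate
15 | (9R,9aS,10R,11S,12R)-tricyclic lactam lactone (target core, C3 lactam carbonyl, H at C13, no pendant lactone) | CC[C@H]1[C@@H]2OC(=O)C(C)[C@@H]2[C@@]23CCC(=O)N2CCCC[C@H]13 | intermediate
16 | (13S)-13-hydroxy derivative of 15 | CC[C@H]1[C@@H]2OC(=O)[C@@](C)(O)[C@@H]2[C@@]23CCC(=O)N2CCCC[C@H]13 | intermediate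
17 | 3-methylfuran-2(5H)-one | CC1=CCOC1=O | starting material
18 | triisopropyl[(3-methylfuran-2-yl)oxy]silane | CC1=C(O[Si](C(C)C)(C(C)C)C(C)C)OC=C1 | intermediate
19 | N,O-silyl acetal of 16 (C3 bearing H and OSiMe2OSiHMe2; C3 epimers) | CC[C@H]1[C@@H]2OC(=O)[C@@](C)(O)[C@@H]2[C@@]23CCC(O[Si](C)(C)O[SiH](C)C)N2CCCC[C@H]13 | intermediate
20 | (3S,18S)-butenolide adduct (target with C19=C20) | CC[C@H]1[C@@H]2OC(=O)[C@@](C)(O)[C@@H]2[C@@]23CC[C@@H]([C@@H]4C=C(C)C(=O)O4)N2CCCC[C@H]13 | intermediate
21 | CNP0260919.2 (3S,9R,9aS,10R,11S,12R,13S,18S,20S) | CC[C@H]1[C@@H]2OC(=O)[C@@](C)(O)[C@@H]2[C@@]23CC[C@@H]([C@@H]4C[C@H](C)C(=O)O4)N2CCCC[C@H]13 | target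

**Totals**
Total steps: 10. Longest linear sequence: 9 (steps 1–7, 9, 10); step 8 is a one-step side branch.

**Three steps most likely to fail**

Step 5, because it creates the congested quaternary C9a and its configuration rests on a kinetic preference that a reversible nitro-Michael addition could erode. Fallback: it sets out from 12 (any C9a epimer ratio) and comes back at 14. Radical denitration (Bu3SnH, AIBN, toluene, 90 °C) converges both epimers on one planar C9a radical, which takes hydrogen from the open convex face to give the denitrated ester F4 (C9a–H trans to the chlorobutyl chain and to the lactone). Aminolysis of the methyl ester with NH2OH gives the hydroxamic acid F5, and carbonyldiimidazole closes it to the 1,4,2-dioxazol-5-one F6. Nitrenoid insertion catalysed by Cp*Ir(8-quinolinolato)Cl with NaB[3,5-(CF3)2C6H3]4 at 40 °C then goes into the γ C–H bond, which is C9a–H, with retention, and delivers 14 with nitrogen on the required face.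

Step 2, because an α,β-disubstituted nitroalkene is a sluggish acceptor for enamines. Fallback: it sets out from 1 and comes back at 7. Nitromethane is added to 1 (Henry reaction, catalytic tetramethylguanidine) to give 6-chloro-1-nitrohexan-2-ol F1, which is dehydrated on basic Al2O3 to (E)-6-chloro-1-nitrohex-1-ene F2. This unhindered nitroalkene takes up butanal 6 under the same catalyst to give (2R,3R)-7-chloro-2-ethyl-3-(nitromethyl)heptanal F3. The primary nitro group of F3 is then added to methyl acrylate (catalytic DBU, MeCN, 0 °C) to give 7, so the three-carbon ester arm is installed after the asymmetric step instead of before it.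

Step 9, because two stereocentres are set by substrate control on a new scaffold and the furan may add to the wrong face of the C3 iminium ion. Fallback: it sets out from 16 and comes back at 21, reversing the order of bond formation at C3 (carbon first, hydrogen last). Tf2O with 2-fluoropyridine (1.05 equiv, −78 °C, the lactam oxygen reacting before the hindered tertiary alcohol) gives the O-triflyl iminium triflate F7. This acylates furan 18 at C5 (Vilsmeier–Haack type) to give the push–pull aminoalkylidene butenolide F8. Hydrogenation (H2, PtO2, AcOH) then delivers hydrogen to C3, C18 and C20 from the less hindered face of the planar dienamine and gives 21, with the opposite sense of induction at C3 to the Mannich addition; C18 in this variant depends on the alkene geometry and may need separation.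

**Further compounds**
F1 | step 2 | 6-chloro-1-nitrohexan-2-ol | OC(CCCCCl)C[N+](=O)[O-]
F2 | step 2 | (E)-6-chloro-1-nitrohex-1-ene | ClCCCC/C=C/[N+](=O)[O-]
F3 | step 2 | (2R,3R)-7-chloro-2-ethyl-3-(nitromethyl)heptanal | CC[C@@H](C=O)[C@@H](CCCCCl)C[N+](=O)[O-]
F4 | step 5 | denitrated ester (12 with H in place of NO2 at C9a, H trans to the chlorobutyl chain) | CC[C@H]1[C@@H]2OC(=O)C(C)[C@@H]2[C@H](CCC(=O)OC)[C@@H]1CCCCCl
F5 | step 5 | hydroxamic acid of F4 | CC[C@H]1[C@@H]2OC(=O)C(C)[C@@H]2[C@H](CCC(=O)NO)[C@@H]1CCCCCl
F6 | step 5 | 3-substituted 1,4,2-dioxazol-5-one from F5 | CC[C@H]1[C@@H]2OC(=O)C(C)[C@@H]2[C@H](CCC3=NOC(=O)O3)[C@@H]1CCCCCl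
F7 | step 9 | O-triflyl iminium triflate of 16 | CC[C@H]1[C@@H]2OC(=O)[C@@](C)(O)[C@@H]2[C@@]23CCC(OS(=O)(=O)C(F)(F)F)=[N+]2CCCC[C@H]13.[O-]S(=O)(=O)C(F)(F)F
F8 | step 9 | aminoalkylidene butenolide (C3=C18, geometry not assigned) | CC[C@H]1[C@@H]2OC(=O)[C@@](C)(O)[C@@H]2[C@@]23CCC(=C4C=C(C)C(=O)O4)N2CCCC[C@H]13
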